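The 2,3-dihydrobenzofuran ring is disconnected at O1–C2 and C3–C3a into phenol 7 (the 2-arylbenzofuran, a 4-substituted guaiacol) and a ferulic acid unit. C3 (the side-chain carbon next to the future CH2OH) and C3a (ortho to O1) are both nucleophilic, so they are joined as radicals. Ag2O oxidation of 7 and of the N-feruloyl camphorsultam 12 should give C3–C3a coupling. The resulting p-quinone methide at C2, which exists because C2 is para-hydroxybenzylic, is closed by O1 to the trans ring. The sultam sets C3; reduction of the acyl sultam then gives the target.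

Key step: step 8

Assumption: (2R)-sultam acyl derivatives are usually attacked on the Cα-Re face, so the (2S)-sultam 10 is taken to expose the Cα-Si face of C8 needed here; if the sense proved opposite, the equally available (2R)-sultam would replace 10 with no other change.

Step 1
Reactants: 1 dihydroconiferyl alcohol, 4-(3-hydroxypropyl)-2-methoxyphenol
Product: 2 4-(3-hydroxypropyl)-2-iodo-6-methoxyphenol
Conditions: I2, NaHCO3, THF/H2O, 0 °C to rt
Reagents that add atoms: iodine, II
Why: Electrophilic aromatic iodination of the phenoxide should go to the only free position ortho to the OH, the para position being blocked by the propyl chain, as in the iodination of vanillin.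

Step 2
Reactants: 3 4-(benzyloxy)-3-methoxybenzaldehyde (O-benzylvanillin)
Product: 4 1-(benzyloxy)-4-ethynyl-2-methoxybenzene
Conditions: dimethyl (1-diazo-2-oxopropyl)phosphonate, K2CO3, MeOH, rt
Reagents that add atoms: dimethyl (1-diazo-2-oxopropyl)phosphonate, COP(=O)(OC)C(=[N+]=[N-])C(C)=O
Why: Seyferth–Gilbert homologation in the Ohira–Bestmann variant, in which the diazomethylphosphonate anion freed by methanolysis adds to the non-enolizable aldehyde and the diazoalkene loses N2 to the terminal alkyne; the benzyl ether is inert.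

Step 3
Reactants: 2 4-(3-hydroxypropyl)-2-iodo-6-methoxyphenol; 4 1-(benzyloxy)-4-ethynyl-2-methoxybenzene
Product: 6 3-{2-[4-(benzyloxy)-3-methoxyphenyl]-7-methoxy-1-benzofuran-5-yl}propan-1-ol, via o-alkynylphenol 5 (not isolated)
Conditions: Pd(PPh3)2Cl2 (cat.), CuI (cat.), Et3N, DMF, rt then 80 °C
Reagents that add atoms: none
Why: Sonogashira coupling of the o-iodophenol with the aryl alkyne should give 5, whose phenol then adds across the alkyne on warming (5-endo-dig cycloisomerization) to the 2-arylbenzofuran; the free primary alcohol does not interfere.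

Step 4
Reactants: 6 3-{2-[4-(benzyloxy)-3-methoxyphenyl]-7-methoxy-1-benzofuran-5-yl}propan-1-ol
Product: 7 4-[5-(3-hydroxypropyl)-7-methoxy-1-benzofuran-2-yl]-2-methoxyphenol
Conditions: H2 (1 atm), Pd/C, EtOAc/MeOH, rt
Reagents that add atoms: none
Why: Hydrogenolysis of the benzyl aryl ether over Pd/C; the C2=C3 bond of the 2-arylbenzofuran belongs to an aromatic ring and should not be reduced under these mild conditions.

Step 5
Reactants: 8 (E)-3-(4-acetoxy-3-methoxyphenyl)prop-2-enoic acid (O-acetylferulic acid)
Product: 9 (E)-3-(4-acetoxy-3-methoxyphenyl)prop-2-enoyl chloride (used crude after evaporation)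
Conditions: (COCl)2, DMF (cat.), CH2Cl2, 0 °C to rt
Reagents that add atoms: oxalyl chloride, ClC(=O)C(=O)Cl
Why: Acid chloride formation through the Vilsmeier-type chloroiminium salt from DMF and (COCl)2; the aryl acetate and the (E)-alkene are inert.

Step 6
Reactants: 9 (E)-3-(4-acetoxy-3-methoxyphenyl)prop-2-enoyl chloride; 10 (2S)-bornane-10,2-sultam, the (+)-enantiomer of 2,10-camphorsultam, (3aR,6S,7aS)
Product: 11 N-[(E)-3-(4-acetoxy-3-methoxyphenyl)prop-2-enoyl]-(2S)-bornane-10,2-sultam
Conditions: 10, NaH, toluene, 0 °C; then 9, rt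
Reagents that add atoms: none
Why: N-Acylation of the sodium salt of the sultam by the acid chloride, the standard way of attaching this auxiliary; the acid chloride reacts far faster than the aryl acetate.

Step 7
Reactants: 11 N-[(E)-3-(4-acetoxy-3-methoxyphenyl)prop-2-enoyl]-(2S)-bornane-10,2-sultam
Product: 12 N-[(E)-3-(4-hydroxy-3-methoxyphenyl)prop-2-enoyl]-(2S)-bornane-10,2-sultam (N-feruloyl sultam)
Conditions: pyrrolidine, CH2Cl2, 0 °C to rt
Reagents that add atoms: none
Why: Chemoselective aminolysis of the phenolic acetate, since an aryl ester is a much better acyl donor than the hindered N-acyl sultam, should free the phenol and leave the enoyl sultam intact.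

Step 8
Reactants: 7 4-[5-(3-hydroxypropyl)-7-methoxy-1-benzofuran-2-yl]-2-methoxyphenol (excess, recovered); 12 N-feruloyl-(2S)-bornane-10,2-sultam (limiting, added slowly)
Product: 14 N-{[(2S,3S)-2-(4-hydroxy-3-methoxyphenyl)-5-[5-(3-hydroxypropyl)-7-methoxy-1-benzofuran-2-yl]-7-methoxy-2,3-dihydro-1-benzofuran-3-yl]carbonyl}-(2S)-bornane-10,2-sultam, via quinone methide 13 (not isolated)
Conditions: Ag2O, CH2Cl2/acetone, rt, dark, N2, 12 added by syringe pump; chromatography or crystallization to remove the minor diastereomer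
Reagents that add atoms: none
Why: Ag2O oxidizes both phenols to phenoxyl radicals; the radical of 12 has high spin density at C8 (the carbon α to the acyl group) and the radical of 7 at its one free ring carbon ortho to oxygen, and their cross-coupling forms C3–C3a, after which the dienone tautomerizes to the phenol of quinone methide 13. The phenolic oxygen then adds to the exocyclic carbon of the quinone methide in a 5-exo-trig conjugate (1,6-) addition, forming O1–C2 and restoring the guaiacyl phenol. The closest known reaction is the biomimetic Ag2O dehydrodimerization of ferulates to phenylcoumarans (8–5 oxidative phenol coupling, a formal oxidative [3+2] annulation), including its camphorsultam-controlled asymmetric version and the cross-coupling of hydroxycinnamates with guaiacyl phenols. C3 is set in the radical coupling by the sultam, which in the s-cis enoyl conformer with C=O anti to the SO2 group should leave one face of C8 open (the Si face, under the stated assumption); C2 is set in the ring closure, which should place aryl and acyl groups trans. The step needs cross- over homo-coupling and C- over O-coupling on 7: an excess of the slowly dimerizing, para-blocked radical of 7 and slow addition of the fast-coupling 12 favour the first, and only the C–C coupled quinone methide can close intramolecularly, which makes it the productive channel. The primary alcohol, the benzofuran and the acyl sultam should be inert to Ag2O at room temperature.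

Step 9
Reactants: 14 N-acyl sultam of the (2S,3S)-dihydrobenzofuran-3-carboxylic acid
Product: 15 4-[(2S,3R)-3-(hydroxymethyl)-5-[5-(3-hydroxypropyl)-7-methoxy-1-benzofuran-2-yl]-7-methoxy-2,3-dihydro-1-benzofuran-2-yl]-2-methoxyphenol (target)
Conditions: LiBH4 (excess), THF/MeOH, 0 °C to rt; aq. NH4Cl
Reagents that add atoms: none
Why: Reductive cleavage of the N-acyl sultam by LiBH4 (hydride addition, collapse to the aldehyde, reduction to the primary alcohol) should release the auxiliary without touching either stereocenter; the change of the C3 descriptor from S to R is only a change of CIP priorities.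

Compound list
1 | dihydroconiferyl alcohol, 4-(3-hydroxypropyl)-2-methoxyphenol | COc1cc(CCCO)ccc1O | starting material
2 | 4-(3-hydroxypropyl)-2-iodo-6-methoxyphenol | COc1cc(CCCO)cc(I)c1O | intermediate
3 | 4-(benzyloxy)-3-methoxybenzaldehyde | COc1cc(C=O)ccc1OCc1ccccc1 | starting material
4 | 1-(benzyloxy)-4-ethynyl-2-methoxybenzene | COc1cc(C#C)ccc1OCc1ccccc1 | intermediate
5 | 2-{[4-(benzyloxy)-3-methoxyphenyl]ethynyl}-4-(3-hydroxypropyl)-6-methoxyphenol (not isolated) | COc1cc(C#Cc2cc(CCCO)cc(OC)c2O)ccc1OCc1ccccc1 | intermediate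
6 | 3-{2-[4-(benzyloxy)-3-methoxyphenyl]-7-methoxy-1-benzofuran-5-yl}propan-1-ol | COc1cc(-c2cc3cc(CCCO)cc(OC)c3o2)ccc1OCc1ccccc1 | intermediate
7 | 4-[5-(3-hydroxypropyl)-7-methoxy-1-benzofuran-2-yl]-2-methoxyphenol | COc1cc(-c2cc3cc(CCCO)cc(OC)c3o2)ccc1O | intermediate
8 | (E)-3-(4-acetoxy-3-methoxyphenyl)prop-2-enoic acid | COc1cc(/C=C/C(=O)O)ccc1OC(C)=O | starting material
9 | (E)-3-(4-acetoxy-3-methoxyphenyl)prop-2-enoyl chloride | COc1cc(/C=C/C(Cl)=O)ccc1OC(C)=O | intermediate
10 | (2S)-bornane-10,2-sultam, (3aR,6S,7aS) | CC1(C)[C@H]2CC[C@@]13CS(=O)(=O)N[C@H]3C2 | starting material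
11 | N-[(E)-3-(4-acetoxy-3-methoxyphenyl)prop-2-enoyl]-(2S)-bornane-10,2-sultam | CC1(C)[C@H]2CC[C@@]13CS(=O)(=O)N(C(=O)/C=C/c4ccc(OC(C)=O)c(OC)c4)[C@H]3C2 | intermediate
12 | N-[(E)-3-(4-hydroxy-3-methoxyphenyl)prop-2-enoyl]-(2S)-bornane-10,2-sultam | CC1(C)[C@H]2CC[C@@]13CS(=O)(=O)N(C(=O)/C=C/c4ccc(O)c(OC)c4)[C@H]3C2 | intermediate
13 | p-quinone methide from C8–C5 coupling of 12 with 7, (R) at the new sp3 carbon (not isolated) | CC1(C)[C@H]2CC[C@@]13CS(=O)(=O)N(C(=O)[C@H](C=C4C=CC(=O)C(OC)=C4)c5cc(-c6cc7cc(CCCO)cc(OC)c7o6)cc(OC)c5O)[C@H]3C2 | intermediate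
14 | N-{[(2S,3S)-2-(4-hydroxy-3-methoxyphenyl)-5-[5-(3-hydroxypropyl)-7-methoxy-1-benzofuran-2-yl]-7-methoxy-2,3-dihydro-1-benzofuran-3-yl]carbonyl}-(2S)-bornane-10,2-sultam | CC1(C)[C@H]2CC[C@@]13CS(=O)(=O)N(C(=O)[C@H]4c5cc(-c6cc7cc(CCCO)cc(OC)c7o6)cc(OC)c5O[C@@H]4c8ccc(O)c(OC)c8)[C@H]3C2 | intermediate
15 | 4-[(2S,3R)-3-(hydroxymethyl)-5-[5-(3-hydroxypropyl)-7-methoxy-1-benzofuran-2-yl]-7-methoxy-2,3-dihydro-1-benzofuran-2-yl]-2-methoxyphenol | COc1cc([C@H]2Oc3c(OC)cc(-c4cc5cc(CCCO)cc(OC)c5o4)cc3[C@@H]2CO)ccc1O | target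

Total step count: 9. Longest linear sequence: 5 steps (3 → 4 → 6 → 7 → 14 → 15, or 8 → 9 → 11 → 12 → 14 → 15).

Steps most likely to fail

Step 8. The cross-coupling may lose to dimerization of 12, to C–O coupling, to coupling through the benzofuran of 7 or to further oxidation of the product, and the facial selectivity of the sultam may be low. The fallback moves the ring-forming coupling onto a cheap, robust phenol that can be used in large excess and builds the benzofuran last. It sets out from 12: Ag2O coupling of 12 with an excess of commercial 4-iodo-2-methoxyphenol (COc1cc(I)ccc1O) should give the N-acyl sultam of the 5-iodo-dihydrobenzofuran acid F1. LiBH4 then gives the iodo diol 4-[(2S,3R)-3-(hydroxymethyl)-5-iodo-7-methoxy-2,3-dihydro-1-benzofuran-2-yl]-2-methoxyphenol F2. Sonogashira coupling with ethynyltrimethylsilane gives the silylalkyne F3, and K2CO3/MeOH gives the terminal alkyne F4. Sonogashira coupling and cycloisomerization of F4 with iodophenol 2, as in step 3, comes back to the route at 15.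

Step 9. Under the basic hydride conditions the C3 position, which is α to the carbonyl and benzylic, may be deprotonated, leading to epimerization or to ring opening by β-elimination of the ring oxygen. The fallback removes the auxiliary under Lewis-acid conditions first. It sets out from 14: transesterification with Ti(OEt)4 in EtOH should give ethyl (2S,3S)-2-(4-hydroxy-3-methoxyphenyl)-5-[5-(3-hydroxypropyl)-7-methoxy-1-benzofuran-2-yl]-7-methoxy-2,3-dihydro-1-benzofuran-3-carboxylate F5, and DIBAL-H in THF at −78 °C reduces the ester and comes back at 15.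

Step 7. Pyrrolidine may add in conjugate fashion to the enoyl sultam or cleave the acyl sultam along with the acetate. The fallback avoids the phenol protecting group altogether. It sets out from 10: acylation with acryloyl chloride (NaH, toluene) gives N-acryloyl-(2S)-bornane-10,2-sultam F6, and a Heck reaction of F6 with 4-iodo-2-methoxyphenol (Pd(OAc)2, P(o-tol)3, Et3N, MeCN, 80 °C) should install the free-phenol aryl group with E geometry and come back at 12.

Further compounds
F1 | step 8 | N-{[(2S,3S)-2-(4-hydroxy-3-methoxyphenyl)-5-iodo-7-methoxy-2,3-dihydro-1-benzofuran-3-yl]carbonyl}-(2S)-bornane-10,2-sultam | CC1(C)[C@H]2CC[C@@]13CS(=O)(=O)N(C(=O)[C@H]4c5cc(I)cc(OC)c5O[C@@H]4c6ccc(O)c(OC)c6)[C@H]3C2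
F2 | step 8 | 4-[(2S,3R)-3-(hydroxymethyl)-5-iodo-7-methoxy-2,3-dihydro-1-benzofuran-2-yl]-2-methoxyphenol | COc1cc([C@H]2Oc3c(OC)cc(I)cc3[C@@H]2CO)ccc1O
F3 | step 8 | 4-[(2S,3R)-3-(hydroxymethyl)-7-methoxy-5-[(trimethylsilyl)ethynyl]-2,3-dihydro-1-benzofuran-2-yl]-2-methoxyphenol | COc1cc([C@H]2Oc3c(OC)cc(C#C[Si](C)(C)C)cc3[C@@H]2CO)ccc1O
F4 | step 8 | 4-[(2S,3R)-5-ethynyl-3-(hydroxymethyl)-7-methoxy-2,3-dihydro-1-benzofuran-2-yl]-2-methoxyphenol | COc1cc([C@H]2Oc3c(OC)cc(C#C)cc3[C@@H]2CO)ccc1O
F5 | step 9 | ethyl (2S,3S)-2-(4-hydroxy-3-methoxyphenyl)-5-[5-(3-hydroxypropyl)-7-methoxy-1-benzofuran-2-yl]-7-methoxy-2,3-dihydro-1-benzofuran-3-carboxylate | CCOC(=O)[C@H]1c2cc(-c3cc4cc(CCCO)cc(OC)c4o3)cc(OC)c2O[C@@H]1c5ccc(O)c(OC)c5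
F6 | step 7 | N-acryloyl-(2S)-bornane-10,2-sultam | C=CC(=O)N1[C@H]2C[C@@H]3CC[C@@]2(CS1(=O)=O)C3(C)C
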